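**Retrosynthetic overview**
1. Target 11 ⇒ dienyl trans-hydroxy benzoate 10: the C1–C6 oxirane is formed last, by hydroxyl-directed epoxidation of the trisubstituted diene terminus (the natural 1,6-desoxy precursor).
2. 10 ⇒ arene oxide 8 + benzoic acid 1: catalytic asymmetric anti opening of the racemising arene 2,3-oxide of benzyl benzoate (8 ⇌ oxepin 9) sets both carbinol centres in one step.
3. 8 ⇒ dibromo epoxide 6 ⇒ mono-epoxide 5 ⇒ 1,4-diene 4: the first oxirane is made on a Birch-derived diene and unveiled as the arene oxide by double dehydrobromination.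
4. 4 ⇒ alcohol 3 ⇒ acid 2 ⇒ benzoic acid 1; every carbon of the target comes from benzoic acid or benzoyl chloride.
5. Ring order: carbocycle from the arene; oxirane one (arene oxide), opened; then oxirane two (1,6-epoxide).

Assumption: the (S,S)-cobalt-salen catalyst is taken to give the (5R,6R)-hydroxy benzoate by analogy with its meso-epoxide openings; if the first run shows the opposite sense, the (R,R)-catalyst is used with nothing else changed.

**Route**

Step 1
Reactants: 1 benzoic acid
Product: 2 cyclohexa-2,5-diene-1-carboxylic acid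
Conditions: Na, NH3(l), EtOH, −78 °C; NH4Cl; aq. HCl
Reagents that add atoms: none
Why: Birch reduction of the benzoate anion protonates C1 and C4 and gives the unconjugated 2,5-diene; no stereocentre is formed.

Step 2
Reactants: 2 cyclohexa-2,5-diene-1-carboxylic acid
Product: 3 (cyclohexa-2,5-dien-1-yl)methanol
Conditions: LiAlH4, Et2O, 0 °C → rt; aq. NaOH work-up
Reagents that add atoms: none
Why: Hydride reduction of the carboxylic acid to the primary alcohol leaves the skipped diene untouched and unconjugated.

Step 3
Reactants: 3 (cyclohexa-2,5-dien-1-yl)methanol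
Product: 4 (cyclohexa-2,5-dien-1-yl)methyl benzoate
Conditions: BzCl, pyridine, DMAP (cat.), CH2Cl2, 0 °C → rt
Reagents that add atoms: benzoyl chloride, O=C(Cl)c1ccccc1
Why: DMAP-catalysed acylation (nucleophilic acyl substitution) of the primary alcohol installs the benzoate that stays to the end.

Step 4
Reactants: 4 (cyclohexa-2,5-dien-1-yl)methyl benzoate
Product: 5 (7-oxabicyclo[4.1.0]hept-3-en-2-yl)methyl benzoate (racemic, mainly oxirane anti to CH2OBz)
Conditions: mCPBA (1.0 equiv), CH2Cl2, 0 °C
Reagents that add atoms: mCPBA (3-chloroperoxybenzoic acid), O=C(OO)c1cccc(Cl)c1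
Why: Prilezhaev epoxidation of one of the two equivalent cis-alkenes with one equivalent of peracid (unreacted 4 is recycled); the stereocentres formed here are all erased in step 6, so the isomer mixture is harmless.

Step 5
Reactants: 5 (7-oxabicyclo[4.1.0]hept-3-en-2-yl)methyl benzoate
Product: 6 (3,4-dibromo-7-oxabicyclo[4.1.0]heptan-2-yl)methyl benzoate (racemic trans-dibromide)
Conditions: Br2 (1.0 equiv), CH2Cl2, −78 °C, dark
Reagents that add atoms: bromine, BrBr
Why: Anti addition of bromine through the bromonium ion to the remaining alkene gives the trans-dibromide, while the oxirane and ester are inert at −78 °C.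

Step 6
Reactants: 6 (3,4-dibromo-7-oxabicyclo[4.1.0]heptan-2-yl)methyl benzoate
Product: 8 (7-oxabicyclo[4.1.0]hepta-2,4-dien-2-yl)methyl benzoate (racemic arene oxide), via allylic bromide 7 (not isolated)
Conditions: DBU (3 equiv), Et2O, 0 °C → rt; filter, use cold
Reagents that add atoms: none
Why: Two successive E2 losses of HBr (the Vogel arene oxide synthesis) give the diene flanking the oxirane, isomers of 7 without an anti hydrogen being epimerised by bromide before they eliminate; 8 is obtained in valence-tautomeric equilibrium with its oxepin and is therefore racemic.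

Step 7
Reactants: 8 (7-oxabicyclo[4.1.0]hepta-2,4-dien-2-yl)methyl benzoate; 1 benzoic acid
Product: 10 [(5R,6R)-6-(benzoyloxy)-5-hydroxycyclohexa-1,3-dien-1-yl]methyl benzoate, via oxepin tautomer 9 (not isolated)
Conditions: benzoic acid (1.05 equiv), [(S,S)-N,N′-bis(3,5-di-tert-butylsalicylidene)cyclohexane-1,2-diaminato]cobalt C36H52CoN2O2 (divalent cobalt, 5 mol%), i-Pr2NEt (1 equiv), air, t-BuOMe, 0 °C
Reagents that add atoms: benzoic acid (compound 1), O=C(O)c1ccccc1
Why: Proposed new method: the trivalent cobalt benzoate formed in situ from the divalent complex, benzoic acid and air binds the oxirane oxygen of 8 while a second catalyst molecule delivers benzoate anti to it (cooperative SN2 opening, as in the known cobalt-salen desymmetrisation of meso epoxides with carboxylic acids, the closest known reaction), and because 8 racemises continuously through oxepin 9 and the catalyst opens only an oxirane carbon of one absolute sense, the enantiomer offering the carbon next to the CH2OBz-bearing carbon (argued to be the more activated, since its cleavage puts no positive charge on the carbon carrying the inductively withdrawing CH2OBz group) is drained, with inversion at C6 (OBz) and retention at C5 (OH), hence the trans (5R,6R) product.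

Step 8
Reactants: 10 [(5R,6R)-6-(benzoyloxy)-5-hydroxycyclohexa-1,3-dien-1-yl]methyl benzoate
Product: 11 [(1S,2S,3R,6S)-2-(benzoyloxy)-3-hydroxy-7-oxabicyclo[4.1.0]hept-4-en-1-yl]methyl benzoate
Conditions: mCPBA (1.2 equiv), CH2Cl2, 0 °C
Reagents that add atoms: mCPBA (3-chloroperoxybenzoic acid), O=C(OO)c1cccc(Cl)c1
Why: Henbest-type hydroxyl-directed peracid epoxidation: A(1,2) strain puts the allylic OBz pseudoaxial on one face and the trans 5-OH pseudoaxial on the other, so the hydrogen-bonded peracid reaches the more nucleophilic trisubstituted C1=C2 bond from the hydroxyl face, setting both oxirane carbons cis to OH and trans to OBz (ee is raised by recrystallising 11).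

**Compound list**
1 | benzoic acid | O=C(O)c1ccccc1 | starting material
2 | cyclohexa-2,5-diene-1-carboxylic acid | O=C(O)C1C=CCC=C1 | intermediate
3 | (cyclohexa-2,5-dien-1-yl)methanol | OCC1C=CCC=C1 | intermediate
4 | (cyclohexa-2,5-dien-1-yl)methyl benzoate | O=C(OCC1C=CCC=C1)c1ccccc1 | intermediate
5 | (7-oxabicyclo[4.1.0]hept-3-en-2-yl)methyl benzoate, racemic, oxirane anti to CH2OBz (one enantiomer of the main isomer drawn) | O=C(OC[C@@H]1C=CC[C@H]2O[C@@H]12)c1ccccc1 | intermediate
6 | (3,4-dibromo-7-oxabicyclo[4.1.0]heptan-2-yl)methyl benzoate, racemic trans-dibromide (one isomer of the mixture drawn) | O=C(OC[C@@H]1[C@H](Br)[C@@H](Br)C[C@H]2O[C@@H]12)c1ccccc1 | intermediate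
7 | (3-bromo-7-oxabicyclo[4.1.0]hept-4-en-2-yl)methyl benzoate, racemic allylic bromide (not isolated) | O=C(OC[C@@H]1[C@H](Br)C=C[C@H]2O[C@@H]12)c1ccccc1 | intermediate
8 | (7-oxabicyclo[4.1.0]hepta-2,4-dien-2-yl)methyl benzoate, racemic arene oxide (the enantiomer that leads to 10 drawn) | O=C(OCC1=CC=C[C@H]2O[C@@H]12)c1ccccc1 | intermediate
9 | (oxepin-3-yl)methyl benzoate, valence tautomer of 8 (not isolated) | O=C(OCC1=COC=CC=C1)c1ccccc1 | intermediate
10 | [(5R,6R)-6-(benzoyloxy)-5-hydroxycyclohexa-1,3-dien-1-yl]methyl benzoate | O=C(OCC1=CC=C[C@@H](O)[C@@H]1OC(=O)c1ccccc1)c1ccccc1 | intermediate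
11 | [(1S,2S,3R,6S)-2-(benzoyloxy)-3-hydroxy-7-oxabicyclo[4.1.0]hept-4-en-1-yl]methyl benzoate | O=C(OC[C@]12O[C@H]1C=C[C@@H](O)[C@@H]2OC(=O)c1ccccc1)c1ccccc1 | target

**Total step count:** 8. **Longest linear sequence:** 8 (fully linear from benzoic acid).

**Three steps most likely to fail**

Step 7 is the least certain. The arene oxide can aromatise to hydroxybenzyl benzoates, and the ee may be modest. The regiochemistry is not secured either: the electronic preference for the carbon next to the substituent is small, and I could not confirm a precedent for it. If the other enantiomer is opened at the distal oxirane carbon, the by-product is the 5-O-benzoyl regioisomer with the same absolute configuration, so yield suffers but not ee. The fallback sets out from 8 and replaces benzoic acid by water. The same cobalt complex, as its trivalent cobalt acetate C38H55CoN2O4, hydrolyses each enantiomer at the oxirane carbon of the sense it accepts. Both enantiomers and both regiochemistries then converge on one diol, [(5R,6R)-5,6-dihydroxycyclohexa-1,3-dien-1-yl]methyl benzoate F1. The less hindered 5-OH is silylated (TESCl, imidazole, CH2Cl2, −40 °C) to [(5R,6R)-6-hydroxy-5-(triethylsilyloxy)cyclohexa-1,3-dien-1-yl]methyl benzoate F2. Benzoylation (BzCl, pyridine, DMAP) gives [(5R,6R)-6-(benzoyloxy)-5-(triethylsilyloxy)cyclohexa-1,3-dien-1-yl]methyl benzoate F3. HF·pyridine in THF at 0 °C removes the silyl group and the route is rejoined at 10.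

Step 8 may give the wrong regiochemistry or face: the free hydroxyl is allylic to the disubstituted C3=C4 bond and could steer the peracid there. The fallback sets out from 10 and uses singlet oxygen instead of a peracid. Photo-oxygenation (O2, hν, tetraphenylporphyrin cat., CH2Cl2, −78 °C) adds across the diene termini on the hydroxyl face to give the endoperoxide [(1R,4R,7S,8S)-7-(benzoyloxy)-8-hydroxy-2,3-dioxabicyclo[2.2.2]oct-5-en-1-yl]methyl benzoate F4. PPh3 (CH2Cl2, −78 → 0 °C) abstracts the less hindered peroxide oxygen, the one on the CH bridgehead. The remaining tertiary alkoxide closes in an SN2′ fashion onto the adjacent alkene carbon, which fixes the oxirane at C1–C6 and the alkene at C4=C5. The route is rejoined at 11.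

Step 6 may fail through aromatisation of the labile arene oxide or through a stalled second elimination when no anti hydrogen is available. The fallback sets out from 5 and builds the diene with one mild E2 instead of two. PhSeCl (CH2Cl2, −78 °C) adds trans to the alkene to give the regioisomers [3-chloro-4-(phenylselanyl)-7-oxabicyclo[4.1.0]heptan-2-yl]methyl benzoate F5 and [4-chloro-3-(phenylselanyl)-7-oxabicyclo[4.1.0]heptan-2-yl]methyl benzoate F6. Oxidation (H2O2, pyridine, CH2Cl2, 0 °C → rt) and selenoxide syn-elimination away from chlorine give the allylic chlorides (3-chloro-7-oxabicyclo[4.1.0]hept-4-en-2-yl)methyl benzoate F7 and (4-chloro-7-oxabicyclo[4.1.0]hept-2-en-2-yl)methyl benzoate F8. A single dehydrochlorination of either with DBU (Et2O, 0 °C) converges on the same diene, and the route is rejoined at 8.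

**Further compounds**
F1 | step 7 | [(5R,6R)-5,6-dihydroxycyclohexa-1,3-dien-1-yl]methyl benzoate | O=C(OCC1=CC=C[C@@H](O)[C@@H]1O)c1ccccc1
F2 | step 7 | [(5R,6R)-6-hydroxy-5-(triethylsilyloxy)cyclohexa-1,3-dien-1-yl]methyl benzoate | O=C(OCC1=CC=C[C@@H](O[Si](CC)(CC)CC)[C@@H]1O)c1ccccc1
F3 | step 7 | [(5R,6R)-6-(benzoyloxy)-5-(triethylsilyloxy)cyclohexa-1,3-dien-1-yl]methyl benzoate | O=C(OCC1=CC=C[C@@H](O[Si](CC)(CC)CC)[C@@H]1OC(=O)c1ccccc1)c1ccccc1
F4 | step 8 | [(1R,4R,7S,8S)-7-(benzoyloxy)-8-hydroxy-2,3-dioxabicyclo[2.2.2]oct-5-en-1-yl]methyl benzoate | O=C(OC[C@]12OO[C@H](C=C1)[C@@H](O)[C@@H]2OC(=O)c1ccccc1)c1ccccc1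
F5 | step 6 | [3-chloro-4-(phenylselanyl)-7-oxabicyclo[4.1.0]heptan-2-yl]methyl benzoate, racemic (one isomer drawn) | O=C(OC[C@@H]1[C@H](Cl)[C@@H]([Se]c3ccccc3)C[C@H]2O[C@@H]12)c1ccccc1
F6 | step 6 | [4-chloro-3-(phenylselanyl)-7-oxabicyclo[4.1.0]heptan-2-yl]methyl benzoate, racemic (one isomer drawn) | O=C(OC[C@@H]1[C@@H]([Se]c3ccccc3)[C@H](Cl)C[C@H]2O[C@@H]12)c1ccccc1
F7 | step 6 | (3-chloro-7-oxabicyclo[4.1.0]hept-4-en-2-yl)methyl benzoate, racemic (one isomer drawn) | O=C(OC[C@@H]1[C@H](Cl)C=C[C@H]2O[C@@H]12)c1ccccc1
F8 | step 6 | (4-chloro-7-oxabicyclo[4.1.0]hept-2-en-2-yl)methyl benzoate, racemic (one isomer drawn) | O=C(OCC1=C[C@H](Cl)C[C@H]2O[C@@H]12)c1ccccc1
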